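The numbers of this flask are invented.

At the start it was impossible to make target in the flask: none of the solid substrate was in solution, so free catalyst had second substrate to bind and no starting material.

solid substrate 0.063 M; second substrate 0.0630 M; coupling partner 0.158 M; free catalyst 63 µM; time 2.0 min

- how much target there is at 2.0 min, in percent of the solid substrate charged
- concentration of starting material in solution at 2.0 min, in percent of saturation

- solid substrate is a solid; its amount is given per volume of the solution
- at the start none of the solid substrate is in solution
- starting material means what is dissolved; the solid is not counted in it
- run time (flask): 2.0 min

    target + free catalyst ⇌ isomer of the product + free catalyst, rate k1*[free catalyst]*[target] forward; the back reaction follows from the equilibrium constant (K1 = 1.8, k1 = 42 L mol⁻¹ s⁻¹)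
    coupling partner + catalyst intermediate A → free catalyst + target (k2 = 74 L mol⁻¹ s⁻¹)
    solid substrate ⇌ starting material, rate k3*(cs3 - [starting material]) while solid is left; crystals form when [starting material] > cs3 (cs3 = 0.062 M, k3 = 0.0058 s⁻¹)
    coupling partner + catalyst intermediate B → free catalyst + second product (k4 = 510 L mol⁻¹ s⁻¹)
    second substrate + free catalyst ⇌ catalyst intermediate B (K5 = 35 L mol⁻¹, k5 = 110 L mol⁻¹ s⁻¹)
    starting material + free catalyst ⇌ catalyst intermediate A (K6 = 950 L mol⁻¹, k6 = 180 L mol⁻¹ s⁻¹)

How high did [starting material] climb in the flask? The solid fed it at 0.0058 s⁻¹ times the gap to saturation. With free catalyst held at its charge, binding drew it off as a pseudo-first-order loss of 0.0113 s⁻¹, faster than that coefficient. The two together made 0.0171 s⁻¹, so I had [starting material] climbing towards 0.0210 M and reaching 0.0183 M by 2.0 min, or 29.5% of saturation.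

Did each binding count? With coupling partner at its charge, catalyst intermediate A went on at 11.7 s⁻¹ and fell back at 0.189 s⁻¹; catalyst intermediate B went on at 80.6 s⁻¹ and fell back at 3.14 s⁻¹, so I counted bindings as products.

Which way did the catalyst go? At the charge of second substrate, 0.0385 M was the crossover, the [starting material] at which free catalyst binds it as fast as it binds second substrate. My [starting material] ended at 0.475 of that, so in my reckoning second product stayed ahead. Summing the bindings gave 26.1% of the charge as target with the catalyst wholly free. But I reckoned the free share falling to 0.731, so I took the mean share and committed to 22.6%.

The forecast said 20% of target, less than mine, and 35% of saturation, more than mine, noting that “The competing second-substrate channel takes much of the free catalyst early on”.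

The flask gave 18.8% of target and 34.0% of saturation.

In the flask at 2.00 min, the second substrate remaining put the crossover at 0.0209 M, level with [starting material] at 0.0211 M, and the forward binding of second substrate ran at 0.99 of that of starting material. In the neighbouring flask charged with 0.016 M of solid substrate, [starting material] at 2.00 min was 0.00681 M against a crossover of 0.0200 M, a ratio of 0.340, and the step to target ran at 0.350 of the step to second product.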